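**Retrosynthetic overview**

- The last operations are methanolysis of one acetate and a global hydrogenolysis (19 benzyl ethers, one C–Br).
- Structural feature: in unit 1, C4 is a diarylmethine carbon bonded to C4a of its own ring A and to C6 of ring A of unit 2. Ring C of unit 1 (O1, C2, C3, C4, C4a, C8a) carries the C2 aryl, C3 oxygen and C4 aryl all equatorial (2,3-trans, 3,4-trans). C4 with its ortho oxygen O1 on C8a is a latent ortho-quinone methide.
- Key disconnection: C4–C3 and O1–C2 of unit 1. Ring C is closed by an oxa-[4+2] cycloaddition of that ortho-quinone methide with the (E)-enol acetate of 3,4-bis(benzyloxy)phenylacetaldehyde.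
- The quinone methide precursor is a salicyl carbinol made from the C6 arylmagnesium of an 8-bromo-6-iodo perbenzylated epicatechin trimer and a protected 2,4,6-trioxygenated benzaldehyde. The trimer comes from two 4β→8 Friedel–Crafts couplings of epicatechin C4 ethers.
- Ring order: the nine rings of units 2 to 4 come intact from epicatechin; rings A and B of unit 1 come from the benzaldehyde and the arylacetic acid; ring C of unit 1 is the only ring formed, and it is formed last.

Key step: step 15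

**Remarks on the chemistry**

- Flavan units are numbered 1 (catechin, top) to 4 (terminal epicatechin). α is the face of the C2 aryl group of a unit, β the opposite face.
- The enantiomer of the phosphoric acid that delivers the required face is used in step 15. Precedent does not fix the sense of induction for this substrate.
- The C8 bromine of unit 2 is a spectator: it directs iodination to C6, caps the electrophile in step 7 and leaves in the final hydrogenolysis.

**Route**

Step 1
Reactants: 1 (−)-epicatechin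
Product: 2 5,7,3',4'-tetra-O-benzyl-(−)-epicatechin
Conditions: BnBr (4.4 equiv), K2CO3, DMF, 0 °C to rt
Reagents that add atoms: benzyl bromide, BrCc1ccccc1
Why: Williamson etherification in which K2CO3 deprotonates only the four phenols, so the secondary 3-OH stays free and C2 and C3 are untouched.

Step 2
Reactants: 2 5,7,3',4'-tetra-O-benzyl-(−)-epicatechin
Product: 3 3,5,7,3',4'-penta-O-benzyl-(−)-epicatechin
Conditions: NaH, BnBr, n-Bu4NI (cat.), DMF, 0 °C to rt
Reagents that add atoms: benzyl bromide, BrCc1ccccc1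
Why: Williamson etherification of the sodium alkoxide of the 3-OH, which removes the last acidic proton so that the later arylmagnesium step is possible.

Step 3
Reactants: 3 3,5,7,3',4'-penta-O-benzyl-(−)-epicatechin
Product: 4 4β-(2-ethoxyethoxy)-3,5,7,3',4'-penta-O-benzylepicatechin
Conditions: DDQ (2 equiv), HOCH2CH2OEt (5 equiv), CH2Cl2, rt
Reagents that add atoms: 2-ethoxyethanol, CCOCCO
Why: DDQ benzylic oxidation by hydride abstraction at C4, which is activated by the trialkoxy ring A, followed by capture of the cation by the alcohol anti to the 3-benzyloxy group to give the 3,4-trans (4β) ether.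

Step 4
Reactants: 4 4β-(2-ethoxyethoxy)-3,5,7,3',4'-penta-O-benzylepicatechin; 3 3,5,7,3',4'-penta-O-benzyl-(−)-epicatechin
Product: 5 per-O-benzyl epicatechin-(4β→8)-epicatechin (units 3 and 4)
Conditions: Me3SiOTf (0.5 equiv), 3 (4 equiv), CH2Cl2, −78 °C; Et3N quench
Reagents that add atoms: none
Why: Lewis-acid-mediated Friedel–Crafts interflavan coupling in which the C4 cation of 4 is attacked by C8 of 3, the most nucleophilic ring A position, anti to the 3-benzyloxy group (new C4 stereocentre β, 3,4-trans), while the excess of 3 suppresses self-condensation of 4.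

Step 5
Reactants: 4 4β-(2-ethoxyethoxy)-3,5,7,3',4'-penta-O-benzylepicatechin
Product: 6 8-bromo-4β-(2-ethoxyethoxy)-3,5,7,3',4'-penta-O-benzylepicatechin
Conditions: NBS (1.0 equiv), CH2Cl2, −40 to 0 °C
Reagents that add atoms: N-bromosuccinimide, O=C1CCC(=O)N1Br
Why: Electrophilic aromatic bromination, which in 5,7-dialkoxyflavans goes to C8, the less hindered and more nucleophilic ring A position, under non-acidic conditions that spare the C4 ether.

Step 6
Reactants: 6 8-bromo-4β-(2-ethoxyethoxy)-3,5,7,3',4'-penta-O-benzylepicatechin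
Product: 7 8-bromo-6-iodo-4β-(2-ethoxyethoxy)-3,5,7,3',4'-penta-O-benzylepicatechin
Conditions: NIS (1.3 equiv), MeCN/CH2Cl2, rt, dark
Reagents that add atoms: N-iodosuccinimide, O=C1CCC(=O)N1I
Why: Electrophilic aromatic iodination at C6, the only free ring A position, which is still activated by three oxygen donors and far more reactive than the catechol ring B; iodine is chosen so that it can later be exchanged for magnesium in the presence of the bromine.

Step 7
Reactants: 7 8-bromo-6-iodo-4β-(2-ethoxyethoxy)-3,5,7,3',4'-penta-O-benzylepicatechin; 5 per-O-benzyl epicatechin-(4β→8)-epicatechin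
Product: 8 8-bromo-6-iodo per-O-benzyl epicatechin-(4β→8)-epicatechin-(4β→8)-epicatechin (halogens on unit 2)
Conditions: Me3SiOTf (1.0 equiv), 5 (1.5 equiv), CH2Cl2, −78 to −40 °C; Et3N quench
Reagents that add atoms: none
Why: Lewis-acid-mediated Friedel–Crafts interflavan coupling in which the doubly halogen-capped electrophile cannot self-condense and its C4 cation is taken by the only free C8 of dimer 5 (unit 3) anti to the 3-benzyloxy group, setting C4 of unit 2 as β.

Step 8
Reactants: 9 2,4,6-trihydroxybenzaldehyde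
Product: 10 2,4-bis(benzyloxy)-6-hydroxybenzaldehyde
Conditions: BnBr (2.1 equiv), K2CO3, DMF, rt
Reagents that add atoms: benzyl bromide, BrCc1ccccc1
Why: Regioselective Williamson etherification in which the 4-OH and one ortho OH react, while the remaining ortho OH is held in a hydrogen bond to the formyl group and is the least nucleophilic.

Step 9
Reactants: 10 2,4-bis(benzyloxy)-6-hydroxybenzaldehyde
Product: 11 2-(allyloxy)-4,6-bis(benzyloxy)benzaldehyde
Conditions: allyl bromide, K2CO3, DMF, 50 °C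
Reagents that add atoms: allyl bromide, C=CCBr
Why: Williamson etherification of the chelated phenol under more forcing conditions; allyl is chosen because it cannot migrate to the later carbinol oxygen and is removable under neutral conditions.

Step 10
Reactants: 8 8-bromo-6-iodo per-O-benzyl epicatechin trimer; 11 2-(allyloxy)-4,6-bis(benzyloxy)benzaldehyde
Product: 13 [2-(allyloxy)-4,6-bis(benzyloxy)phenyl](C6-aryl)methanol of the per-O-benzyl 8-bromo trimer (both carbinol epimers), via trimer C6-arylmagnesium chloride 12 (not isolated)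
Conditions: i-PrMgCl·LiCl (1.1 equiv), THF, −20 °C; then 11 (2 equiv), −20 °C to rt; pH 7 phosphate buffer
Reagents that add atoms: isopropylmagnesium chloride–lithium chloride, CC(C)[Mg]Cl.[Li]Cl (supplies the MgCl of intermediate 12 only; none of its atoms remain in 13)
Why: Iodine–magnesium exchange, chemoselective for the C–I bond over the C–Br bond and favoured by the two ortho benzyloxy groups, followed by 1,2-addition of the arylmagnesium to the aldehyde; the new carbinol centre is formed without control, which is harmless because it is erased in step 15.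

Step 11
Reactants: 13 allyl-protected carbinol of the 8-bromo trimer
Product: 14 [2-hydroxy-4,6-bis(benzyloxy)phenyl](C6-aryl)methanol of the per-O-benzyl 8-bromo trimer (both carbinol epimers)
Conditions: Pd(PPh3)4 (5 mol%), morpholine (5 equiv), THF, rt; filtration through Et3N-deactivated silica
Reagents that add atoms: none
Why: Tsuji–Trost-type deallylation in which the aryl allyl ether ionises to a π-allylpalladium complex that morpholine intercepts, under neutral conditions that leave the benzyl ethers, the hindered electron-rich aryl bromide and the acid-labile diarylcarbinol intact.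

Step 12
Reactants: 15 3,4-dihydroxyphenylacetic acid
Product: 16 benzyl 2-[3,4-bis(benzyloxy)phenyl]acetate
Conditions: BnBr (3.3 equiv), K2CO3, DMF, 60 °C
Reagents that add atoms: benzyl bromide, BrCc1ccccc1
Why: Williamson-type O-alkylation of both phenoxides and of the carboxylate in one operation.

Step 13
Reactants: 16 benzyl 2-[3,4-bis(benzyloxy)phenyl]acetate
Product: 17 2-[3,4-bis(benzyloxy)phenyl]acetaldehyde
Conditions: i-Bu2AlH (1.1 equiv), CH2Cl2, −78 °C; aq. potassium sodium tartrate
Reagents that add atoms: none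
Why: Partial ester reduction in which the tetrahedral aluminium hemiacetal persists at −78 °C and releases the aldehyde only on work-up; the aldehyde is used at once because arylacetaldehydes self-condense.

Step 14
Reactants: 17 2-[3,4-bis(benzyloxy)phenyl]acetaldehyde
Product: 18 (E)-2-[3,4-bis(benzyloxy)phenyl]ethenyl acetate
Conditions: Ac2O, KOAc, 120 °C; (E)-isomer isolated by chromatography and crystallisation
Reagents that add atoms: acetic anhydride, CC(=O)OC(C)=O
Why: Enol acetylation by O-acylation of the styrene-conjugated enolate under equilibrating conditions, in which the (E)-isomer with aryl and acetoxy trans is expected to predominate and is separated from the (Z)-isomer.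

Step 15
Reactants: 14 [2-hydroxy-4,6-bis(benzyloxy)phenyl](C6-aryl)methanol of the 8-bromo trimer (both epimers); 18 (E)-2-[3,4-bis(benzyloxy)phenyl]ethenyl acetate
Product: 20 protected tetramer with unit 1 as 3-O-acetyl-5,7,3',4'-tetra-O-benzylcatechin linked 4α→6 to the per-O-benzyl 8-bromo trimer, via ortho-quinone methide 19 (not isolated)
Conditions: 3,3'-bis(2,4,6-triisopropylphenyl)-1,1'-binaphthyl-2,2'-diyl hydrogen phosphate (10 mol%, enantiomer chosen for 2R,3S in unit 1), 18 (5 equiv), 5 Å molecular sieves, CH2Cl2, −40 to 0 °C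
Reagents that add atoms: none
Why: Proposed new method: the phosphoric acid protonates the doubly benzylic hydroxyl of either epimer of 14 and water leaves, so both epimers converge on the planar ortho-quinone methide 19, held as a hydrogen-bonded ion pair with the chiral phosphate, which adds alkene 18 in an asynchronous inverse-electron-demand oxa-[4+2] cycloaddition; the closest known reaction type is the chiral phosphoric acid or N-triflylphosphoramide catalysed [4+2] annulation of ortho-quinone methides from 2-hydroxybenzhydrols with styrenes and enol derivatives, which has not been shown for a β-acyloxystyrene or for a methide carrying an oligoflavan. Ring C of unit 1 closes in a six-membered [4+2] mode, the methide carbon (C4) bonding first to the acetoxy-bearing alkene carbon (C3) and the quinone methide oxygen (O1) then closing on the benzylic carbon (C2). The regiochemistry follows from the alkene polarisation: acetoxy is a poor donor, whereas the 3,4-bis(benzyloxy)phenyl group stabilises the developing positive charge at C2, so 18 should react as a styrene and not as an enol. C2 and C3 take the 2,3-trans relationship from the (E)-alkene (a stepwise closure would also place the aryl group equatorial), and C4 becomes trans to the acetate through the acetoxy-exo half-chair that leads to the all-equatorial chroman. The absolute configuration (2R,3S at C2 and C3, unit-2 aryl on the α face at C4) has to be imposed by the chiral phosphate on the face of the methide carbon, because the stereocentres of the trimer are at least four bonds away; the wrong-face adduct is a diastereomer and can be removed by chromatography. The step also needs chemoselectivity against Friedel–Crafts capture of 19 by the free C6–H positions of units 3 and 4, which their two flanking benzyloxy groups and the fivefold excess of 18 should secure.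

Step 16
Reactants: 20 protected tetramer, unit 1 as 3-O-acetate
Product: 21 protected tetramer with free 3-OH on unit 1
Conditions: K2CO3, MeOH/THF, rt
Reagents that add atoms: none
Why: Base-catalysed transesterification (methanolysis) of the only ester; with no free phenol present there is no pathway for base-induced epimerisation at C2.

Step 17
Reactants: 21 protected tetramer with free 3-OH on unit 1
Product: 22 CNP0228086.1
Conditions: H2 (1 atm), Pd(OH)2/C, NaOAc (1.5 equiv), THF/MeOH/H2O, rt; Sephadex LH-20, lyophilisation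
Reagents that add atoms: none
Why: Catalytic hydrogenolysis of all 19 benzyl ethers with concurrent hydrodebromination at C8 of unit 2, the acetate buffer taking up the HBr so that the acid-labile interflavan bonds are not cleaved; no stereocentre is involved.

**Compound list**

1 | (−)-epicatechin, (2R,3R) | Oc1cc(O)c2c(c1)O[C@H](c1ccc(O)c(O)c1)[C@H](O)C2 | starting material
2 | 5,7,3',4'-tetra-O-benzyl-(−)-epicatechin (2R,3R; 3-OH free) | c9ccccc9COc1cc(OCc9ccccc9)c2c(c1)O[C@H](c1ccc(OCc9ccccc9)c(OCc9ccccc9)c1)[C@H](O)C2 | intermediate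
3 | 3,5,7,3',4'-penta-O-benzyl-(−)-epicatechin (2R,3R) | c9ccccc9COc1cc(OCc9ccccc9)c2c(c1)O[C@H](c1ccc(OCc9ccccc9)c(OCc9ccccc9)c1)[C@H](OCc9ccccc9)C2 | intermediate
4 | 4β-(2-ethoxyethoxy)-3,5,7,3',4'-penta-O-benzylepicatechin (2,3-cis, 3,4-trans) | c9ccccc9COc1cc(OCc9ccccc9)c2c(c1)O[C@H](c1ccc(OCc9ccccc9)c(OCc9ccccc9)c1)[C@H](OCc9ccccc9)[C@H]2OCCOCC | intermediate
5 | per-O-benzyl epicatechin-(4β→8)-epicatechin (decabenzyl dimer, units 3 and 4) | c1c(OCc9ccccc9)cc(OCc9ccccc9)c3c1O[C@H](c1ccc(OCc9ccccc9)c(OCc9ccccc9)c1)[C@H](OCc9ccccc9)[C@H]3c1c(OCc9ccccc9)cc(OCc9ccccc9)c3c1O[C@H](c1ccc(OCc9ccccc9)c(OCc9ccccc9)c1)[C@H](OCc9ccccc9)C3 | intermediate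
6 | 8-bromo-4β-(2-ethoxyethoxy)-3,5,7,3',4'-penta-O-benzylepicatechin | c9ccccc9COc1cc(OCc9ccccc9)c2c(c1Br)O[C@H](c1ccc(OCc9ccccc9)c(OCc9ccccc9)c1)[C@H](OCc9ccccc9)[C@H]2OCCOCC | intermediate
7 | 8-bromo-6-iodo-4β-(2-ethoxyethoxy)-3,5,7,3',4'-penta-O-benzylepicatechin | c9ccccc9COc1c(I)c(OCc9ccccc9)c2c(c1Br)O[C@H](c1ccc(OCc9ccccc9)c(OCc9ccccc9)c1)[C@H](OCc9ccccc9)[C@H]2OCCOCC | intermediate
8 | 8-bromo-6-iodo per-O-benzyl epicatechin-(4β→8)-epicatechin-(4β→8)-epicatechin (pentadecabenzyl trimer, halogens on unit 2) | Ic1c(OCc9ccccc9)c(Br)c2c(c1OCc9ccccc9)[C@H](c1c(OCc9ccccc9)cc(OCc9ccccc9)c3c1O[C@H](c1ccc(OCc9ccccc9)c(OCc9ccccc9)c1)[C@H](OCc9ccccc9)[C@H]3c1c(OCc9ccccc9)cc(OCc9ccccc9)c3c1O[C@H](c1ccc(OCc9ccccc9)c(OCc9ccccc9)c1)[C@H](OCc9ccccc9)C3)[C@@H](OCc9ccccc9)[C@@H](c1ccc(OCc9ccccc9)c(OCc9ccccc9)c1)O2 | intermediate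
9 | 2,4,6-trihydroxybenzaldehyde | O=Cc1c(O)cc(O)cc1O | starting material
10 | 2,4-bis(benzyloxy)-6-hydroxybenzaldehyde | O=Cc1c(O)cc(OCc9ccccc9)cc1OCc9ccccc9 | intermediate
11 | 2-(allyloxy)-4,6-bis(benzyloxy)benzaldehyde | O=Cc1c(OCC=C)cc(OCc9ccccc9)cc1OCc9ccccc9 | intermediate
12 | C6-arylmagnesium chloride of the per-O-benzyl 8-bromo trimer (not isolated) | Cl[Mg]c1c(OCc9ccccc9)c(Br)c2c(c1OCc9ccccc9)[C@H](c1c(OCc9ccccc9)cc(OCc9ccccc9)c3c1O[C@H](c1ccc(OCc9ccccc9)c(OCc9ccccc9)c1)[C@H](OCc9ccccc9)[C@H]3c1c(OCc9ccccc9)cc(OCc9ccccc9)c3c1O[C@H](c1ccc(OCc9ccccc9)c(OCc9ccccc9)c1)[C@H](OCc9ccccc9)C3)[C@@H](OCc9ccccc9)[C@@H](c1ccc(OCc9ccccc9)c(OCc9ccccc9)c1)O2 | intermediate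
13 | [2-(allyloxy)-4,6-bis(benzyloxy)phenyl](C6-aryl)methanol of the per-O-benzyl 8-bromo trimer, both carbinol epimers | C=CCOc1cc(OCc9ccccc9)cc(OCc9ccccc9)c1C(O)c1c(OCc9ccccc9)c(Br)c2c(c1OCc9ccccc9)[C@H](c1c(OCc9ccccc9)cc(OCc9ccccc9)c3c1O[C@H](c1ccc(OCc9ccccc9)c(OCc9ccccc9)c1)[C@H](OCc9ccccc9)[C@H]3c1c(OCc9ccccc9)cc(OCc9ccccc9)c3c1O[C@H](c1ccc(OCc9ccccc9)c(OCc9ccccc9)c1)[C@H](OCc9ccccc9)C3)[C@@H](OCc9ccccc9)[C@@H](c1ccc(OCc9ccccc9)c(OCc9ccccc9)c1)O2 | intermediate
14 | [2-hydroxy-4,6-bis(benzyloxy)phenyl](C6-aryl)methanol of the per-O-benzyl 8-bromo trimer, both carbinol epimers | Oc1cc(OCc9ccccc9)cc(OCc9ccccc9)c1C(O)c1c(OCc9ccccc9)c(Br)c2c(c1OCc9ccccc9)[C@H](c1c(OCc9ccccc9)cc(OCc9ccccc9)c3c1O[C@H](c1ccc(OCc9ccccc9)c(OCc9ccccc9)c1)[C@H](OCc9ccccc9)[C@H]3c1c(OCc9ccccc9)cc(OCc9ccccc9)c3c1O[C@H](c1ccc(OCc9ccccc9)c(OCc9ccccc9)c1)[C@H](OCc9ccccc9)C3)[C@@H](OCc9ccccc9)[C@@H](c1ccc(OCc9ccccc9)c(OCc9ccccc9)c1)O2 | intermediate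
15 | 3,4-dihydroxyphenylacetic acid | OC(=O)Cc1ccc(O)c(O)c1 | starting material
16 | benzyl 2-[3,4-bis(benzyloxy)phenyl]acetate | O=C(OCc9ccccc9)Cc1ccc(OCc9ccccc9)c(OCc9ccccc9)c1 | intermediate
17 | 2-[3,4-bis(benzyloxy)phenyl]acetaldehyde | O=CCc1ccc(OCc9ccccc9)c(OCc9ccccc9)c1 | intermediate
18 | (E)-2-[3,4-bis(benzyloxy)phenyl]ethenyl acetate | CC(=O)O/C=C/c1ccc(OCc9ccccc9)c(OCc9ccccc9)c1 | intermediate
19 | ortho-quinone methide, 3,5-bis(benzyloxy)-6-(arylmethylidene)cyclohexa-2,4-dien-1-one with aryl = C6 of the per-O-benzyl 8-bromo trimer (not isolated; alkene geometry not fixed) | O=C1C=C(OCc9ccccc9)C=C(OCc9ccccc9)C1=Cc1c(OCc9ccccc9)c(Br)c2c(c1OCc9ccccc9)[C@H](c1c(OCc9ccccc9)cc(OCc9ccccc9)c3c1O[C@H](c1ccc(OCc9ccccc9)c(OCc9ccccc9)c1)[C@H](OCc9ccccc9)[C@H]3c1c(OCc9ccccc9)cc(OCc9ccccc9)c3c1O[C@H](c1ccc(OCc9ccccc9)c(OCc9ccccc9)c1)[C@H](OCc9ccccc9)C3)[C@@H](OCc9ccccc9)[C@@H](c1ccc(OCc9ccccc9)c(OCc9ccccc9)c1)O2 | intermediate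
20 | protected tetramer (3-O-acetyl-5,7,3',4'-tetra-O-benzyl on unit 1, 8-bromo-penta-O-benzyl on unit 2, penta-O-benzyl on units 3 and 4) | c9ccccc9COc1cc(OCc9ccccc9)c2c(c1)O[C@H](c1ccc(OCc9ccccc9)c(OCc9ccccc9)c1)[C@@H](OC(C)=O)[C@@H]2c1c(OCc9ccccc9)c(Br)c2c(c1OCc9ccccc9)[C@H](c1c(OCc9ccccc9)cc(OCc9ccccc9)c3c1O[C@H](c1ccc(OCc9ccccc9)c(OCc9ccccc9)c1)[C@H](OCc9ccccc9)[C@H]3c1c(OCc9ccccc9)cc(OCc9ccccc9)c3c1O[C@H](c1ccc(OCc9ccccc9)c(OCc9ccccc9)c1)[C@H](OCc9ccccc9)C3)[C@@H](OCc9ccccc9)[C@@H](c1ccc(OCc9ccccc9)c(OCc9ccccc9)c1)O2 | intermediate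
21 | same tetramer with free 3-OH on unit 1 (19 benzyl ethers, C8 bromine on unit 2) | c9ccccc9COc1cc(OCc9ccccc9)c2c(c1)O[C@H](c1ccc(OCc9ccccc9)c(OCc9ccccc9)c1)[C@@H](O)[C@@H]2c1c(OCc9ccccc9)c(Br)c2c(c1OCc9ccccc9)[C@H](c1c(OCc9ccccc9)cc(OCc9ccccc9)c3c1O[C@H](c1ccc(OCc9ccccc9)c(OCc9ccccc9)c1)[C@H](OCc9ccccc9)[C@H]3c1c(OCc9ccccc9)cc(OCc9ccccc9)c3c1O[C@H](c1ccc(OCc9ccccc9)c(OCc9ccccc9)c1)[C@H](OCc9ccccc9)C3)[C@@H](OCc9ccccc9)[C@@H](c1ccc(OCc9ccccc9)c(OCc9ccccc9)c1)O2 | intermediate
22 | CNP0228086.1 | Oc1cc(O)c2c(c1)O[C@H](c1ccc(O)c(O)c1)[C@@H](O)[C@@H]2c1c(O)cc2c(c1O)[C@H](c1c(O)cc(O)c3c1O[C@H](c1ccc(O)c(O)c1)[C@H](O)[C@H]3c1c(O)cc(O)c3c1O[C@H](c1ccc(O)c(O)c1)[C@H](O)C3)[C@@H](O)[C@@H](c1ccc(O)c(O)c1)O2 | target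

**Step count and risks**

Total step count: 17. Longest linear sequence: 11 steps (steps 1, 2, 3, 5, 6, 7, 10, 11, 15, 16, 17).

Steps most likely to fail:

1. Step 15 (carries the label). The risks are:
   - the phosphate may discriminate the two faces of the methide carbon poorly;
   - the alkene may react as an enol rather than as a styrene;
   - the hindered, strongly stabilised methide may be captured by arene C–H positions or may not react at all.

   Fallback by known interflavan Friedel–Crafts chemistry with orthogonal oxygen and sulfur leaving groups. It sets out from 6 (with dimer 5 and commercial (+)-catechin) and comes back to the route at 20.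
   - 6 is exchanged at C4 with 2,6-dimethylbenzenethiol (BF3·OEt2, CH2Cl2, −78 °C) to the thioether 8-bromo-4β-(2,6-dimethylphenylsulfanyl)-penta-O-benzylepicatechin F1, whose only free ring A position is C6.
   - (+)-Catechin is benzylated (BnBr, K2CO3, DMF) to 5,7,3',4'-tetra-O-benzylcatechin F2, oxidised at C4 (DDQ, 2-ethoxyethanol, CH2Cl2) to 4-(2-ethoxyethoxy)-tetra-O-benzylcatechin F3 and acetylated (Ac2O, pyridine) to 3-O-acetyl-4-(2-ethoxyethoxy)-tetra-O-benzylcatechin F4.
   - Coupling of F4 with F1 (BF3·OEt2, CH2Cl2, −78 °C) should give the dimer [3-O-acetyl-tetra-O-benzylcatechin]-(4α→6)-[8-bromo-4β-(2,6-dimethylphenylsulfanyl)-penta-O-benzylepicatechin] F5. The hard Lewis acid ionises the C4 ether and leaves the arylthio group alone, the C8 bromine leaves only C6 to attack, and the C3 acetate steers the 3,4-trans (4α) approach.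
   - Thiophilic activation of F5 (AgBF4, THF/CH2Cl2, 0 °C) in the presence of 5 should then form the unit 2–unit 3 bond (4β→8) and give 20.

2. Step 7. Ionisation of the C4 ether may be sluggish because both ring A ether groups are flanked by halogens, capture by the bulky dimer may be slow, and the C6 iodine may be lost or transferred under the Lewis acid.

   Fallback by top-down assembly with a small nucleophile and a thio leaving group. It sets out from 4 and 7 and comes back at 8.
   - 4 is converted (2,6-dimethylbenzenethiol, BF3·OEt2, CH2Cl2, −78 °C) to 4β-(2,6-dimethylphenylsulfanyl)-penta-O-benzylepicatechin F6.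
   - 7 is coupled with an excess of this monomeric nucleophile (BF3·OEt2, −78 °C, short contact time) to the dimer [8-bromo-6-iodo-penta-O-benzylepicatechin]-(4β→8)-[4β-(2,6-dimethylphenylsulfanyl)-penta-O-benzylepicatechin] F7.
   - The thio group of F7 is activated without Brønsted acid (AgBF4, THF/CH2Cl2, 0 °C) in the presence of an excess of 3, which should give 8.

3. Step 10. The iodine–magnesium exchange may be incomplete, or the addition of a doubly ortho-flanked arylmagnesium to a doubly ortho-flanked, electron-rich aldehyde may be too slow, so that the aryl metal is merely protonated on work-up.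

   Fallback by reversed polarity. It sets out from 8 (through 12, generated as in step 10) and comes back at 14, leaving out 13 and step 11.
   - 12 is quenched with the small electrophile DMF to the 6-carbaldehyde of the per-O-benzyl 8-bromo trimer F8.
   - Bromomagnesium 3,5-bis(benzyloxy)phenoxide F9, made from commercial 3,5-bis(benzyloxy)phenol and EtMgBr and used in excess in toluene/CH2Cl2 at rt, is then added. This is the known ortho-specific hydroxyalkylation of magnesium phenoxides through a six-membered chelate. The two ortho positions are equivalent and the para position is not reached, so 14 should form directly with the free phenol.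

**Further compounds**

F1 | step 15 | 8-bromo-4β-(2,6-dimethylphenylsulfanyl)-3,5,7,3',4'-penta-O-benzylepicatechin | c9ccccc9COc1cc(OCc9ccccc9)c2c(c1Br)O[C@H](c1ccc(OCc9ccccc9)c(OCc9ccccc9)c1)[C@H](OCc9ccccc9)[C@H]2Sc1c(C)cccc1C
F2 | step 15 | 5,7,3',4'-tetra-O-benzyl-(+)-catechin (2R,3S) | c9ccccc9COc1cc(OCc9ccccc9)c2c(c1)O[C@H](c1ccc(OCc9ccccc9)c(OCc9ccccc9)c1)[C@@H](O)C2
F3 | step 15 | 4-(2-ethoxyethoxy)-5,7,3',4'-tetra-O-benzylcatechin (C4 configuration left open; it is erased on ionisation) | c9ccccc9COc1cc(OCc9ccccc9)c2c(c1)O[C@H](c1ccc(OCc9ccccc9)c(OCc9ccccc9)c1)[C@@H](O)C2OCCOCC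
F4 | step 15 | 3-O-acetyl-4-(2-ethoxyethoxy)-5,7,3',4'-tetra-O-benzylcatechin (C4 configuration left open) | c9ccccc9COc1cc(OCc9ccccc9)c2c(c1)O[C@H](c1ccc(OCc9ccccc9)c(OCc9ccccc9)c1)[C@@H](OC(C)=O)C2OCCOCC
F5 | step 15 | [3-O-acetyl-5,7,3',4'-tetra-O-benzylcatechin]-(4α→6)-[8-bromo-4β-(2,6-dimethylphenylsulfanyl)-penta-O-benzylepicatechin] | c9ccccc9COc1cc(OCc9ccccc9)c2c(c1)O[C@H](c1ccc(OCc9ccccc9)c(OCc9ccccc9)c1)[C@@H](OC(C)=O)[C@@H]2c1c(OCc9ccccc9)c(Br)c2c(c1OCc9ccccc9)[C@H](Sc1c(C)cccc1C)[C@@H](OCc9ccccc9)[C@@H](c1ccc(OCc9ccccc9)c(OCc9ccccc9)c1)O2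
F6 | step 7 | 4β-(2,6-dimethylphenylsulfanyl)-3,5,7,3',4'-penta-O-benzylepicatechin | c9ccccc9COc1cc(OCc9ccccc9)c2c(c1)O[C@H](c1ccc(OCc9ccccc9)c(OCc9ccccc9)c1)[C@H](OCc9ccccc9)[C@H]2Sc1c(C)cccc1C
F7 | step 7 | [8-bromo-6-iodo-penta-O-benzylepicatechin]-(4β→8)-[4β-(2,6-dimethylphenylsulfanyl)-penta-O-benzylepicatechin] | Ic1c(OCc9ccccc9)c(Br)c2c(c1OCc9ccccc9)[C@H](c1c(OCc9ccccc9)cc(OCc9ccccc9)c3c1O[C@H](c1ccc(OCc9ccccc9)c(OCc9ccccc9)c1)[C@H](OCc9ccccc9)[C@H]3Sc1c(C)cccc1C)[C@@H](OCc9ccccc9)[C@@H](c1ccc(OCc9ccccc9)c(OCc9ccccc9)c1)O2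
F8 | step 10 | 6-carbaldehyde of per-O-benzyl 8-bromo epicatechin-(4β→8)-epicatechin-(4β→8)-epicatechin (formyl on C6 of unit 2) | O=Cc1c(OCc9ccccc9)c(Br)c2c(c1OCc9ccccc9)[C@H](c1c(OCc9ccccc9)cc(OCc9ccccc9)c3c1O[C@H](c1ccc(OCc9ccccc9)c(OCc9ccccc9)c1)[C@H](OCc9ccccc9)[C@H]3c1c(OCc9ccccc9)cc(OCc9ccccc9)c3c1O[C@H](c1ccc(OCc9ccccc9)c(OCc9ccccc9)c1)[C@H](OCc9ccccc9)C3)[C@@H](OCc9ccccc9)[C@@H](c1ccc(OCc9ccccc9)c(OCc9ccccc9)c1)O2
F9 | step 10 | bromomagnesium 3,5-bis(benzyloxy)phenoxide | Br[Mg]Oc1cc(OCc9ccccc9)cc(OCc9ccccc9)c1
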